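**Turning time.** Turn the time first. By hand, a flask that has halted gains nothing from more hours, and Tuesday's run shows such a halt: Q reads 50.1% at 4.00 h and 50.5% at 6.00 h, a step near the scatter.

| setting | Saturday's | Tuesday's | flask |
|---|---|---|---|
| Z | 2 M | 1 M | 2.0 M |
| remark | the very flask that is asked about, followed so far | run made earlier |  |
| time |  |  | 15 h |

- Saturday's (time / min: Q / %, X / %): 4.00: 11.8, 24.3; 12.0: 21.6, 30.6; 20.0: 29.5, 27.9; 30.0: 37.1, 25.3; 40.0: 43.6, 22.1; 60.0: 53.8, 18.9; 80.0: 60.0, 16.1
- Tuesday's (time / h: Q / %, X / %): 0.333: 22.8, 30.4; 1.00: 37.2, 24.1; 1.50: 43.0, 22.8; 2.50: 48.1, 20.1; 4.00: 50.1, 19.3; 5.00: 49.6, 18.8; 6.00: 50.5, 19.0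

(readings scatter by 0.3 percentage points)

- a reading or a percentage of Q counts all its forms, free or not

1. Q at 15 h, in percent of the Z charged
2. X at 15 h, in percent of the Z charged

**Turning charge.** Now turn the charge of Z. Dissolved species joined by first-order steps keep their percentages whatever the charge, yet Saturday's run at 2 M reads 60.0% of Q at 80.0 min, past Tuesday's halt. So I look for a concentration that holds instead of a percentage, and I suppose that Q crystallises at its solubility limit.

**The remainder.** Tuesday's halt leaves 0.495 M of material outside Q, which I call c_rest, the concentration of what is not Q once Q has crystallised. Within it, c_X reads 0.190 M. Saturday's last reading still has 0.800 M outside Q, more than c_rest, so that run has further to go. At 15 h I therefore reckon 75.2% of Q and 9.50% of X.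

**The result.** The forecast gives 73% of Q and 10.7% of X, holding that “the run is at its plateau”. The flask gives 75.2% of Q and 9.60% of X.

    X ⇌ E (K = 0.860, k = 0.390 /min)
    L ⇌ Q, rate k2*(cs2 - [Q]) while solid is left; crystals form when [Q] > cs2 (solubility = 0.120 M, k = 0.620 /min)
    Z ⇌ Q (K = 0.870, k = 0.0610 /min)
    E ⇌ Z (k = 0.300 /min)
    Q ⇌ X (K = 1.60, k = 0.0220 /min)

**The reason.** The limit of solubility of Q has the largest single effect on X in this flask: without that limit, this flask ends at 31.2% of X instead of 9.60%. Here c_rest is 24.8% of the charge, standing as Z at 6.90%, X at 9.60% and E at 8.26%, beside L at 69.2%. At 0.80 M of Z, c_rest and c_X give 38.1% of Q and 23.8% of X, and that flask, with L at 23.1%, holds 38.1% of Q and 24.0% of X.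

The earlier runs and the new flask were generated by integration with constants of no real substance; scatter was added.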